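The central ring of the dibenzofuran core carries, going from furan C3 to furan C2, an oxygenated carbon (C1), the lactone O-carbon (C2), the phenyl carbon (C3) and the ketone carbon (C4). These four atoms are read as a phenyl-substituted squarate unit annulated across the furan C2=C3 bond. The route therefore rests on thermal ring expansion of a 4-(benzofuran-2-yl)cyclobutenone: one heating opens the four-membered ring to a dienylketene and closes the fully substituted six-membered ring onto benzofuran C3 with every substituent in place. The precursor is a 4-methoxy-2-isopropoxy-3-phenylcyclobutenone built from diisopropyl squarate by two ordered aryllithium additions. A tethered arylacetate condensation then closes the butenolide.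

Key step: step 5

Remark: dibenzofuran locants are used for all tricyclic compounds (C4a and C9b are the former benzofuran C2 and C3). The target has no stereocentre, so every stereocentre met on the way is racemic and transient.

Step 1
Reactants: 1 3,4-dimethoxyphenol; 2 bromoacetaldehyde diethyl acetal
Product: 3 2-(3,4-dimethoxyphenoxy)acetaldehyde diethyl acetal
Conditions: K2CO3, DMF, 120 °C
Reagents that add atoms: none
Why: Williamson ether synthesis, in which the phenoxide displaces the primary bromide by SN2 while the base-stable acetal is untouched.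

Step 2
Reactants: 3 2-(3,4-dimethoxyphenoxy)acetaldehyde diethyl acetal
Product: 4 5,6-dimethoxybenzofuran
Conditions: polyphosphoric acid, toluene, 110 °C
Reagents that add atoms: none
Why: Acid-promoted cyclodehydration of an aryloxyacetaldehyde acetal (intramolecular Friedel–Crafts attack of the oxocarbenium ion, then loss of the second ethanol), which should close at the unhindered ring position para to the 3-methoxy group and not between two oxygens.

Step 3
Reactants: 4 5,6-dimethoxybenzofuran; 5 diisopropyl squarate
Product: 8 racemic 4-(5,6-dimethoxybenzofuran-2-yl)-2,3-diisopropoxy-4-methoxycyclobut-2-en-1-one, via 2-lithio-5,6-dimethoxybenzofuran 6 (not isolated), via squarate-adduct lithium alkoxide 7 (not isolated)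
Conditions: n-BuLi, THF, −78 to 0 °C; 5, −78 °C; MeOTf, −78 °C to rt
Reagents that add atoms: methyl trifluoromethanesulfonate, COS(=O)(=O)C(F)(F)F
Why: Benzofuran is lithiated selectively at C2 (alpha to oxygen), the aryllithium adds 1,2 to one squarate carbonyl at low temperature and the lithium alkoxide is O-methylated in the same pot; the new quaternary carbon forms racemic and is destroyed in step 5.

Step 4
Reactants: 8 racemic 4-(5,6-dimethoxybenzofuran-2-yl)-2,3-diisopropoxy-4-methoxycyclobut-2-en-1-one; 9 phenyllithium
Product: 12 racemic 4-(5,6-dimethoxybenzofuran-2-yl)-2-isopropoxy-4-methoxy-3-phenylcyclobut-2-en-1-one, via phenyl carbinol lithium alkoxide 10 (not isolated), via tertiary allylic trifluoroacetate 11 (not isolated)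
Conditions: PhLi, THF, −78 °C; then (CF3CO)2O, −78 °C; H2O work-up
Reagents that add atoms: water, O
Why: 1,2-Addition to the remaining carbonyl followed by 1,3-carbonyl transposition, in which the trifluoroacetylated tertiary alkoxide ionises to an alkoxy-stabilised cyclobutenyl cation that water captures at the distal isopropoxy carbon with loss of propan-2-ol, so that phenyl ends up next to the quaternary carbon; the carbinol stereocentre is transient and the quaternary centre stays racemic.

Step 5
Reactants: 12 racemic 4-(5,6-dimethoxybenzofuran-2-yl)-2-isopropoxy-4-methoxy-3-phenylcyclobut-2-en-1-one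
Product: 15 2-isopropoxy-4,7,8-trimethoxy-3-phenyldibenzofuran-1-ol, via dienylketene 13 (not isolated), via 9bH-dibenzofuran-1-one tautomer 14 (not isolated)
Conditions: p-xylene, 138 °C, Ar
Reagents that add atoms: none
Why: Heating triggers conrotatory 4π electrocyclic opening of the cyclobutenone, which breaks the C1–C4 bond and gives dienylketene 13; the 4-methoxy donor rotates outward (torquoselectivity of donor substituents), so the benzofuran-2-yl group ends up cis to the ketene. The ketene carbon then bonds to benzofuran C3 in a thermal disrotatory 6π electrocyclisation, the only ring closed in the step, a six-membered ring made of the four squarate carbons plus furan C2 and C3. Tautomerisation of the 9bH-dienone 14 restores aromaticity and should give the phenol. The closest known reaction type is the thermal ring expansion of squarate-derived 4-aryl- and 4-heteroaryl-4-alkoxycyclobutenones to annulated hydroquinone monoethers. No lasting stereocentre is formed, because the racemic quaternary carbon of 12 and the transient C9b–H centre of 14 both become sp2. The only selectivity needed is the order of substituents, which is fixed in 12: C3 is the sole position of the 2-substituted benzofuran that the ketene can reach, and a ketene of the wrong geometry can revert to 12 and reopen.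

Step 6
Reactants: 15 2-isopropoxy-4,7,8-trimethoxy-3-phenyldibenzofuran-1-ol
Product: 16 2-isopropoxy-7,8-dimethoxy-3-phenyldibenzofuran-1,4-dione
Conditions: (NH4)2Ce(NO3)6, MeCN/H2O, 0 °C
Reagents that add atoms: water, O
Why: Oxidative demethylation of a para-methoxyphenol to the para-quinone by two one-electron oxidations with the tetravalent cerium salt, water adding at the methoxy-bearing carbon and methanol leaving; the free phenol is oxidised much faster than the dimethoxybenzo ring.

Step 7
Reactants: 16 2-isopropoxy-7,8-dimethoxy-3-phenyldibenzofuran-1,4-dione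
Product: 17 2-hydroxy-7,8-dimethoxy-3-phenyldibenzofuran-1,4-dione
Conditions: 1 M NaOH (aq), THF, 0 °C to rt; then 1 M HCl
Reagents that add atoms: sodium hydroxide, [Na+].[OH-]
Why: Addition–elimination at C2 of the vinylogous ester, in which hydroxide adds beta to the C4 carbonyl and expels isopropoxide, giving a resonance-stabilised hydroxyquinone anion that resists further attack until it is acidified.

Step 8
Reactants: 17 2-hydroxy-7,8-dimethoxy-3-phenyldibenzofuran-1,4-dione; 18 4-methoxyphenylacetyl chloride
Product: 21 target tri-O-methyl ether (7,8-dimethoxy-3-phenyldibenzofuran-4-one fused at C1–C2 to a butenolide: lactone O on C2 then lactone C=O then C(4-methoxyphenyl) doubly bonded to C1), via quinonyl 4-methoxyphenylacetate 19 (not isolated), via tertiary aldol lactone 20 (not isolated)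
Conditions: Et3N, CH2Cl2, 0 °C; then DBU (cat.), rt
Reagents that add atoms: none
Why: O-Acylation of the vinylogous acid gives an activated ester whose benzylic CH2 enolises readily; the enolate adds 5-exo-trig to C1, the only carbonyl within reach, and E1cB loss of water gives the butenolide (intramolecular Knoevenagel, Perkin-type condensation as in 3-arylcoumarin synthesis), the ring fixing the alkene geometry.

Step 9
Reactants: 21 target tri-O-methyl ether
Product: 22 target CNP0139113.0 (the same butenolide-fused dibenzofuran-4-one with 7,8-dihydroxy groups, 3-phenyl and a 4-hydroxyphenyl group on the butenolide alpha-carbon)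
Conditions: BBr3, CH2Cl2, −78 °C to rt; then H2O
Reagents that add atoms: none
Why: Lewis-acid ether cleavage, in which BBr3 complexes each aryl methyl ether and bromide removes the methyl group by SN2, the aryl borates being hydrolysed on work-up; the enol lactone and quinone methide carry no O-alkyl bond and there is no stereocentre to disturb.

Compound list
1 | 3,4-dimethoxyphenol | COc1ccc(O)cc1OC | starting material
2 | bromoacetaldehyde diethyl acetal | CCOC(CBr)OCC | starting material
3 | 2-(3,4-dimethoxyphenoxy)acetaldehyde diethyl acetal | CCOC(COc1ccc(OC)c(OC)c1)OCC | intermediate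
4 | 5,6-dimethoxybenzofuran | COc1cc2ccoc2cc1OC | intermediate
5 | diisopropyl squarate | CC(C)OC1=C(OC(C)C)C(=O)C1=O | starting material
6 | 2-lithio-5,6-dimethoxybenzofuran (not isolated) | [Li]c1cc2cc(OC)c(OC)cc2o1 | intermediate
7 | lithium alkoxide of the 1,2-adduct of 6 to 5, racemic (not isolated) | [Li]OC1(c2cc3cc(OC)c(OC)cc3o2)C(OC(C)C)=C(OC(C)C)C1=O | intermediate
8 | racemic 4-(5,6-dimethoxybenzofuran-2-yl)-2,3-diisopropoxy-4-methoxycyclobut-2-en-1-one | COC1(c2cc3cc(OC)c(OC)cc3o2)C(OC(C)C)=C(OC(C)C)C1=O | intermediate
9 | phenyllithium | [Li]c1ccccc1 | starting material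
10 | lithium alkoxide of the phenyl carbinol from 8, racemic diastereomer mixture (not isolated) | COC1(c2cc3cc(OC)c(OC)cc3o2)C(OC(C)C)=C(OC(C)C)C1(O[Li])c1ccccc1 | intermediate
11 | trifluoroacetate of the phenyl carbinol, racemic diastereomer mixture (not isolated) | COC1(c2cc3cc(OC)c(OC)cc3o2)C(OC(C)C)=C(OC(C)C)C1(OC(=O)C(F)(F)F)c1ccccc1 | intermediate
12 | racemic 4-(5,6-dimethoxybenzofuran-2-yl)-2-isopropoxy-4-methoxy-3-phenylcyclobut-2-en-1-one | COC1(c2cc3cc(OC)c(OC)cc3o2)C(c2ccccc2)=C(OC(C)C)C1=O | intermediate
13 | dienylketene, benzofuranyl cis to the ketene-bearing carbon (not isolated) | O=C=C(OC(C)C)/C(c1ccccc1)=C(OC)\c1cc2cc(OC)c(OC)cc2o1 | intermediate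
14 | 2-isopropoxy-4,7,8-trimethoxy-3-phenyl-9bH-dibenzofuran-1-one, racemic (not isolated) | COC1=C2Oc3cc(OC)c(OC)cc3C2C(=O)C(OC(C)C)=C1c1ccccc1 | intermediate
15 | 2-isopropoxy-4,7,8-trimethoxy-3-phenyldibenzofuran-1-ol | COc1cc2oc3c(OC)c(-c4ccccc4)c(OC(C)C)c(O)c3c2cc1OC | intermediate
16 | 2-isopropoxy-7,8-dimethoxy-3-phenyldibenzofuran-1,4-dione | COc1cc2oc3c(c2cc1OC)C(=O)C(OC(C)C)=C(c1ccccc1)C3=O | intermediate
17 | 2-hydroxy-7,8-dimethoxy-3-phenyldibenzofuran-1,4-dione | COc1cc2oc3c(c2cc1OC)C(=O)C(O)=C(c1ccccc1)C3=O | intermediate
18 | 4-methoxyphenylacetyl chloride | COc1ccc(CC(Cl)=O)cc1 | starting material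
19 | 7,8-dimethoxy-1,4-dioxo-3-phenyldibenzofuran-2-yl 4-methoxyphenylacetate (not isolated) | COc1ccc(CC(=O)OC2=C(c3ccccc3)C(=O)c3oc4cc(OC)c(OC)cc4c3C2=O)cc1 | intermediate
20 | tertiary aldol lactone, racemic diastereomer mixture (not isolated) | O=C1OC2=C(c3ccccc3)C(=O)c3oc4cc(OC)c(OC)cc4c3C2(O)C1c1ccc(OC)cc1 | intermediate
21 | tri-O-methyl ether of the target | O=C1OC2=C(c3ccccc3)C(=O)c3oc4cc(OC)c(OC)cc4c3C2=C1c1ccc(OC)cc1 | intermediate
22 | target CNP0139113.0 | O=C1OC2=C(c3ccccc3)C(=O)c3oc4cc(O)c(O)cc4c3C2=C1c1ccc(O)cc1 | target

Total step count: 9. Longest linear sequence: 9 steps (1 to 22); compounds 2, 5, 9 and 18 enter as purchased reagents.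

Steps most likely to fail

Step 4. The carbonyl next to the quaternary carbon may be attacked sluggishly by phenyllithium. After ionisation, the phenyl-bearing cation may be captured at the wrong terminus or lose the methoxy group of the quaternary carbon, so the transposition may not be clean. The fallback sets out from 8 and brings the phenyl group in late by cross-coupling. Reduction of 8 with LiAlH(O-t-Bu)3 (THF, −78 °C) followed by the same (CF3CO)2O/water transposition of the smaller, secondary carbinol should give racemic 4-(5,6-dimethoxybenzofuran-2-yl)-2-isopropoxy-4-methoxycyclobut-2-en-1-one F1, with hydrogen at C3. Thermolysis as in step 5 should give 2-isopropoxy-4,7,8-trimethoxydibenzofuran-1-ol F2, and (NH4)2Ce(NO3)6 oxidation should give 2-isopropoxy-7,8-dimethoxydibenzofuran-1,4-dione F3. Bromination at the free C3 (Br2, NaOAc, AcOH) should give 3-bromo-2-isopropoxy-7,8-dimethoxydibenzofuran-1,4-dione F4. Suzuki–Miyaura coupling with PhB(OH)2 (Pd(PPh3)4, a zerovalent palladium catalyst, K2CO3, toluene/H2O) would come back to the route at 16.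

Step 8. The activated quinonyl ester may lose its acyl group again, by ketene elimination from the enolate or by adventitious hydrolysis, faster than the aldol closure occurs, or the aldol adduct may not dehydrate. The fallback sets out from 17 and closes the ring by olefination instead of aldol condensation. Commercial diethyl 4-methoxybenzylphosphonate is deprotonated with LiN(i-Pr)2 and carboxylated with CO2 to 2-(diethoxyphosphoryl)-2-(4-methoxyphenyl)acetic acid F5. Its acid chloride ((COCl)2, cat. DMF) acylates 17 (pyridine, CH2Cl2) to the quinonyl phosphonoacetate F6. Intramolecular Horner–Wadsworth–Emmons reaction onto the C1 carbonyl (LiCl, DBU, MeCN) expels phosphate irreversibly and would come back at 21.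

Step 9. Lewis-acid demethylation of the finished pigment may be accompanied by opening of the enol lactone or conjugate addition of bromide to the quinone methide, and the freed catechol may be oxidised on work-up. The fallback sets out from 17 and moves the demethylation ahead of the butenolide closure. BBr3 on the robust hydroxyquinone should give 2,7,8-trihydroxy-3-phenyldibenzofuran-1,4-dione F7. Perkin-type condensation with 4-hydroxyphenylacetic acid in Ac2O/NaOAc at reflux should give the tri-O-acetate of the target F8. Mild aqueous acid hydrolysis of the three aryl acetates (HCl, aqueous acetone, 50 °C) would come back at 22.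

Further compounds
F1 | step 4 | racemic 4-(5,6-dimethoxybenzofuran-2-yl)-2-isopropoxy-4-methoxycyclobut-2-en-1-one | COC1(c2cc3cc(OC)c(OC)cc3o2)C=C(OC(C)C)C1=O
F2 | step 4 | 2-isopropoxy-4,7,8-trimethoxydibenzofuran-1-ol | COc1cc2oc3c(OC)cc(OC(C)C)c(O)c3c2cc1OC
F3 | step 4 | 2-isopropoxy-7,8-dimethoxydibenzofuran-1,4-dione | COc1cc2oc3c(c2cc1OC)C(=O)C(OC(C)C)=CC3=O
F4 | step 4 | 3-bromo-2-isopropoxy-7,8-dimethoxydibenzofuran-1,4-dione | COc1cc2oc3c(c2cc1OC)C(=O)C(OC(C)C)=C(Br)C3=O
F5 | step 8 | 2-(diethoxyphosphoryl)-2-(4-methoxyphenyl)acetic acid | CCOP(=O)(OCC)C(C(O)=O)c1ccc(OC)cc1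
F6 | step 8 | 7,8-dimethoxy-1,4-dioxo-3-phenyldibenzofuran-2-yl 2-(diethoxyphosphoryl)-2-(4-methoxyphenyl)acetate (racemic) | CCOP(=O)(OCC)C(C(=O)OC1=C(c2ccccc2)C(=O)c2oc3cc(OC)c(OC)cc3c2C1=O)c1ccc(OC)cc1
F7 | step 9 | 2,7,8-trihydroxy-3-phenyldibenzofuran-1,4-dione | Oc1cc2oc3c(c2cc1O)C(=O)C(O)=C(c1ccccc1)C3=O
F8 | step 9 | tri-O-acetate of the target | O=C1OC2=C(c3ccccc3)C(=O)c3oc4cc(OC(C)=O)c(OC(C)=O)cc4c3C2=C1c1ccc(OC(C)=O)cc1
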